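The central cyclohexene (C1 quaternary, C2 bearing the indol-5-yl group, C3=C4, C5, C6) is the [4+2] retron of two identical 5-dienylindole halves. Its C1 methyl stands cis to the C2 indolyl group, exactly where an endo activating group would end up. One half is therefore kept as diene 7. In the other, the future C1 methyl is carried as a formyl group (2-styrylacrolein 10). A chiral oxazaborolidinium-catalysed Diels–Alder reaction unites both halves at the hindered C1–C2 bond and at C5–C6, closing the ring and setting both stereocentres at once. The formyl group is afterwards reduced to the methyl group.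

Key step: step 7

Assumption: the sense of induction in step 7 follows the accepted pre-transition-state picture for 2-substituted acroleins bound to this catalyst family. Both antipodes of the oxazaborolidine are commercial, so the antipode would serve if the sense proved opposite.

Step 1
Reactants: 1 5-bromo-1H-indole; 2 isoprene
Product: 3 5-bromo-3-(2-methylbut-3-en-2-yl)-1H-indole
Conditions: [Rh(cod)Cl]2 (2.5 mol %), DTBM-SEGPHOS (5 mol %), camphorsulfonic acid (10 mol %), 2 (5 equiv), ClCH2CH2Cl, 60 °C, sealed tube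
Reagents that add atoms: none
Why: Rhodium-hydride-catalysed hydroheteroarylation of isoprene (catalytic reverse prenylation of indoles), in which H–Rh addition to the isopropenyl terminus gives a 1,1-dimethylallyl rhodium species that indole C3 attacks at its tertiary end, while the aryl bromide is inert to the monovalent rhodium catalyst.

Step 2
Reactants: 3 5-bromo-3-(2-methylbut-3-en-2-yl)-1H-indole
Product: 4 5-bromo-3-(2-methylbut-3-en-2-yl)-1-tosylindole
Conditions: TsCl, 50 % aq NaOH, Bu4NHSO4 (cat.), toluene, 0 °C to rt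
Reagents that add atoms: 4-toluenesulfonyl chloride, Cc1ccc(S(=O)(=O)Cl)cc1
Why: Phase-transfer N-sulfonylation, which shuts down the N and C2 nucleophilicity of the indole for the later enolate, palladium and Lewis acid steps.

Step 3
Reactants: 4 5-bromo-3-(2-methylbut-3-en-2-yl)-1-tosylindole; 5 methyl vinyl ketone
Product: 6 (E)-4-[3-(2-methylbut-3-en-2-yl)-1-tosylindol-5-yl]but-3-en-2-one
Conditions: Pd(OAc)2 (5 mol %), P(o-tol)3 (12 mol %), Et3N, 5 (3 equiv), MeCN, 85 °C
Reagents that add atoms: none
Why: Mizoroki–Heck reaction, in which the unhindered electron-poor enone inserts far faster than the neopentyl-type vinyl group of the side chain, and syn insertion followed by syn β-hydride elimination gives the E enone.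

Step 4
Reactants: 6 (E)-4-[3-(2-methylbut-3-en-2-yl)-1-tosylindol-5-yl]but-3-en-2-one
Product: 7 3-(2-methylbut-3-en-2-yl)-5-[(1E)-3-methylbuta-1,3-dien-1-yl]-1-tosylindole
Conditions: Ph3PCH3Br, KOtBu, THF, 0 °C to rt; stored cold
Reagents that add atoms: methyltriphenylphosphonium bromide, C[P+](c1ccccc1)(c1ccccc1)c1ccccc1.[Br-]
Why: Wittig methylenation, which attacks the enone carbonyl in 1,2-fashion and leaves the E alkene and the sulfonamide untouched.

Step 5
Reactants: 6 (E)-4-[3-(2-methylbut-3-en-2-yl)-1-tosylindol-5-yl]but-3-en-2-one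
Product: 9 (3E)-4-[3-(2-methylbut-3-en-2-yl)-1-tosylindol-5-yl]buta-1,3-dien-2-yl trifluoromethanesulfonate, via potassium dienolate 8 (not isolated)
Conditions: KN(SiMe3)2, THF, −78 °C; then PhNTf2, −78 to 0 °C
Reagents that add atoms: N-phenylbis(trifluoromethanesulfonimide), O=S(=O)(N(c1ccccc1)S(=O)(=O)C(F)(F)F)C(F)(F)F; potassium hexamethyldisilazide, C[Si](C)(C)[N-][Si](C)(C)C.[K+] (potassium only in 8)
Why: Enol triflate synthesis, by kinetic deprotonation at the only enolisable position (the methyl group) and O-sulfonylation of the cross-conjugated enolate.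

Step 6
Reactants: 9 (3E)-4-[3-(2-methylbut-3-en-2-yl)-1-tosylindol-5-yl]buta-1,3-dien-2-yl trifluoromethanesulfonate
Product: 10 (3E)-2-methylidene-4-[3-(2-methylbut-3-en-2-yl)-1-tosylindol-5-yl]but-3-enal
Conditions: Pd(PPh3)4 (5 mol %), LiCl, CO (1 atm), Bu3SnH (slow addition), THF, 50 °C; used at once as a cold solution
Reagents that add atoms: carbon monoxide, [C-]#[O+]
Why: Palladium-catalysed reductive carbonylation (formylation) of an enol triflate through oxidative addition to zerovalent palladium, CO insertion and hydride transfer from tin, with slow hydride addition keeping direct and conjugate reduction down.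

Step 7
Reactants: 7 3-(2-methylbut-3-en-2-yl)-5-[(1E)-3-methylbuta-1,3-dien-1-yl]-1-tosylindole; 10 (3E)-2-methylidene-4-[3-(2-methylbut-3-en-2-yl)-1-tosylindol-5-yl]but-3-enal
Product: 11 (1R,2S)-4-methyl-2-[3-(2-methylbut-3-en-2-yl)-1-tosylindol-5-yl]-1-{(E)-2-[3-(2-methylbut-3-en-2-yl)-1-tosylindol-5-yl]ethenyl}cyclohex-3-ene-1-carbaldehyde
Conditions: (S)-3,3-diphenyl-1-(2-methylphenyl)tetrahydro-1H,3H-pyrrolo[1,2-c][1,3,2]oxazaborole (20 mol %), Tf2NH (18 mol %), 7 (1.5 equiv), CH2Cl2, −78 to −40 °C
Reagents that add atoms: none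
Why: The N-protonated oxazaborolidine binds the formyl oxygen of 10 (s-trans enal, formyl C–H···O contact), which lowers the LUMO of the CH2=C(CHO) unit, and diene 7 adds in a concerted but asynchronous suprafacial [4+2] cycloaddition in which the C5–C6 bond runs ahead of the C1–C2 bond. The closest known reaction type is the oxazaborolidinium-catalysed enantioselective Diels–Alder reaction of 2-substituted acroleins with acyclic dienes. The six-membered carbocycle is closed by intermolecular cycloaddition, C2 to C5 coming from 7 and C1 and C6 from 10. C1 is controlled by the catalyst, whose phenyl group covers one face of the bound enal so that the diene reaches the Si face of the α-carbon, and C2 is controlled relative to C1 by the Alder endo rule, the boron-bound formyl group lying under the E-configured diene and so ending cis to the C2 indolyl group while the styryl group ends exo and trans. Regioselectivity is secured because the 1-aryl and 3-methyl groups of 7 both put the largest HOMO coefficient on its terminal CH2, which pairs with the β-CH2 of the enal (matched ortho and para orientation). Cross-reaction over self-addition of 10 is secured by the excess of the more electron-rich 7 at low temperature, a slight deficit of Tf2NH avoids free acid, and the tosylated indoles and the hindered 1,1-dimethylallyl vinyl groups stay inert.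

Step 8
Reactants: 11 (1R,2S)-bis(N-tosyl) cyclohexene carbaldehyde
Product: 12 (1R,2S)-4-methyl-2-[3-(2-methylbut-3-en-2-yl)-1H-indol-5-yl]-1-{(E)-2-[3-(2-methylbut-3-en-2-yl)-1H-indol-5-yl]ethenyl}cyclohex-3-ene-1-carbaldehyde
Conditions: NaOH (aq), MeOH/THF, 60 °C
Reagents that add atoms: none
Why: Basic cleavage of N-sulfonylindoles (indolide as leaving group on sulfur), safe for an aldehyde without α-hydrogen and too mild to touch C2–H, and placed before any hydrazine is present so that no tosyl hydrazide, a diimide source that would reduce the vinyl groups, can form.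

Step 9
Reactants: 12 (1R,2S)-bis(N–H) cyclohexene carbaldehyde
Product: 14 5-[(E)-2-{(1S,2R)-1,4-dimethyl-2-[3-(2-methylbut-3-en-2-yl)-1H-indol-5-yl]cyclohex-3-en-1-yl}ethenyl]-3-(2-methylbut-3-en-2-yl)-1H-indole (target), via hydrazone 13 (not isolated)
Conditions: N2H4·H2O (excess), EtOH, 80 °C, argon; evaporate; then KOtBu (6 equiv), DMSO, rt
Reagents that add atoms: hydrazine hydrate, NN.O (nitrogen only in 13)
Why: Wolff–Kishner reduction in its room-temperature KOtBu/DMSO variant, in which tautomerisation of the hydrazone anion to the diazene anion and loss of N2 leave the methyl group without touching C1 (the descriptors change only through priority), while prior deprotonation of both indole N–H groups makes the para-linked C2–H far less acidic and so guards C2 and the position of the C3=C4 bond.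

Compound list
1 | 5-bromo-1H-indole | Brc1ccc2[nH]ccc2c1 | starting material
2 | isoprene | C=CC(C)=C | starting material
3 | 5-bromo-3-(2-methylbut-3-en-2-yl)-1H-indole | C=CC(C)(C)c1c[nH]c2ccc(Br)cc12 | intermediate
4 | 5-bromo-3-(2-methylbut-3-en-2-yl)-1-tosylindole | C=CC(C)(C)c1cn(S(=O)(=O)c2ccc(C)cc2)c2ccc(Br)cc12 | intermediate
5 | methyl vinyl ketone | C=CC(C)=O | starting material
6 | (E)-4-[3-(2-methylbut-3-en-2-yl)-1-tosylindol-5-yl]but-3-en-2-one | CC(=O)/C=C/c1ccc2c(c1)c(C(C)(C)C=C)cn2S(=O)(=O)c1ccc(C)cc1 | intermediate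
7 | 3-(2-methylbut-3-en-2-yl)-5-[(1E)-3-methylbuta-1,3-dien-1-yl]-1-tosylindole | C=C(C)/C=C/c1ccc2c(c1)c(C(C)(C)C=C)cn2S(=O)(=O)c1ccc(C)cc1 | intermediate
8 | potassium (3E)-4-[3-(2-methylbut-3-en-2-yl)-1-tosylindol-5-yl]buta-1,3-dien-2-olate | [K+].C=C([O-])/C=C/c1ccc2c(c1)c(C(C)(C)C=C)cn2S(=O)(=O)c1ccc(C)cc1 | intermediate
9 | (3E)-4-[3-(2-methylbut-3-en-2-yl)-1-tosylindol-5-yl]buta-1,3-dien-2-yl trifluoromethanesulfonate | C=C(OS(=O)(=O)C(F)(F)F)/C=C/c1ccc2c(c1)c(C(C)(C)C=C)cn2S(=O)(=O)c1ccc(C)cc1 | intermediate
10 | (3E)-2-methylidene-4-[3-(2-methylbut-3-en-2-yl)-1-tosylindol-5-yl]but-3-enal | C=C(C=O)/C=C/c1ccc2c(c1)c(C(C)(C)C=C)cn2S(=O)(=O)c1ccc(C)cc1 | intermediate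
11 | (1R,2S)-4-methyl-2-[3-(2-methylbut-3-en-2-yl)-1-tosylindol-5-yl]-1-{(E)-2-[3-(2-methylbut-3-en-2-yl)-1-tosylindol-5-yl]ethenyl}cyclohex-3-ene-1-carbaldehyde | C=CC(C)(C)c1cn(S(=O)(=O)c2ccc(C)cc2)c2ccc(/C=C/[C@]3(C=O)CCC(C)=C[C@H]3c3ccc4c(c3)c(C(C)(C)C=C)cn4S(=O)(=O)c3ccc(C)cc3)cc12 | intermediate
12 | (1R,2S)-4-methyl-2-[3-(2-methylbut-3-en-2-yl)-1H-indol-5-yl]-1-{(E)-2-[3-(2-methylbut-3-en-2-yl)-1H-indol-5-yl]ethenyl}cyclohex-3-ene-1-carbaldehyde | C=CC(C)(C)c1c[nH]c2ccc(/C=C/[C@]3(C=O)CCC(C)=C[C@H]3c3ccc4[nH]cc(C(C)(C)C=C)c4c3)cc12 | intermediate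
13 | (E)-hydrazone of aldehyde 12, (1R,2S) | C=CC(C)(C)c1c[nH]c2ccc(/C=C/[C@]3(/C=N/N)CCC(C)=C[C@H]3c3ccc4[nH]cc(C(C)(C)C=C)c4c3)cc12 | intermediate
14 | 5-[(E)-2-{(1S,2R)-1,4-dimethyl-2-[3-(2-methylbut-3-en-2-yl)-1H-indol-5-yl]cyclohex-3-en-1-yl}ethenyl]-3-(2-methylbut-3-en-2-yl)-1H-indole | C=CC(C)(C)c1c[nH]c2ccc(/C=C/[C@]3(C)CCC(C)=C[C@H]3c3ccc4[nH]cc(C(C)(C)C=C)c4c3)cc12 | target

Total step count: 9. Longest linear sequence: 8 steps (1, 2, 3, 5, 6, 7, 8, 9); step 4 is the branch to the diene.

Steps most likely to fail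

1. Step 7.
- What may go wrong: the styryl π-system may compete with the formyl group for the endo position, which would cost diastereocontrol. The dienophile may add to itself, or it may react through its C=C–C=O unit in a hetero-Diels–Alder mode.
- Fallback (sets out from 7, comes back at 14): the activating group is given up. Compound 7 is detosylated (NaOH, MeOH/THF) to the free monomer 3-(2-methylbut-3-en-2-yl)-5-[(1E)-3-methylbuta-1,3-dien-1-yl]-1H-indole F1. This is dimerised in an uncatalysed thermal Diels–Alder reaction (toluene, 120 °C, radical inhibitor). The diastereomer with aryl and styryl groups trans is separated on silica, and its enantiomers are separated on a chiral stationary phase to give 14.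

2. Step 9.
- What may go wrong: base may induce migration of the ring alkene into conjugation with the C2 aryl group. The developing carbanion may add to the neighbouring styryl group. Adventitious diimide may reduce the vinyl groups.
- Fallback (sets out from 12, comes back at 14): deoxygenation by hydride displacement. NaBH4 (MeOH, 0 °C) reduces 12 to the neopentyl alcohol [(1R,2S)-4-methyl-2-[3-(2-methylbut-3-en-2-yl)-1H-indol-5-yl]-1-{(E)-2-[3-(2-methylbut-3-en-2-yl)-1H-indol-5-yl]ethenyl}cyclohex-3-en-1-yl]methanol F2. MsCl/Et3N (CH2Cl2, 0 °C) leaves the indole N–H groups alone and gives the corresponding methanesulfonate F3. Excess LiEt3BH (THF, 65 °C) displaces the sulfonate to give 14.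

3. Step 6.
- What may go wrong: the vinylpalladium species or the product enal may be over-reduced by the tin hydride. The 2-formyl diene may also dimerise while it is kept warm.
- Fallback (sets out from 9, comes back at 10): the one-carbon unit is brought in at the alcohol level. Stille coupling of 9 with Bu3SnCH2OH (Pd(PPh3)4, LiCl, dioxane, 90 °C) gives the storable dienyl carbinol (3E)-2-methylidene-4-[3-(2-methylbut-3-en-2-yl)-1-tosylindol-5-yl]but-3-en-1-ol F4. This is oxidised with MnO2 (CH2Cl2, rt) to 10 immediately before the cycloaddition.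

Further compounds
F1 | step 7 | 3-(2-methylbut-3-en-2-yl)-5-[(1E)-3-methylbuta-1,3-dien-1-yl]-1H-indole | C=C(C)/C=C/c1ccc2[nH]cc(C(C)(C)C=C)c2c1
F2 | step 9 | [(1R,2S)-4-methyl-2-[3-(2-methylbut-3-en-2-yl)-1H-indol-5-yl]-1-{(E)-2-[3-(2-methylbut-3-en-2-yl)-1H-indol-5-yl]ethenyl}cyclohex-3-en-1-yl]methanol | C=CC(C)(C)c1c[nH]c2ccc(/C=C/[C@]3(CO)CCC(C)=C[C@H]3c3ccc4[nH]cc(C(C)(C)C=C)c4c3)cc12
F3 | step 9 | methanesulfonate of alcohol F2, (1R,2S) | C=CC(C)(C)c1c[nH]c2ccc(/C=C/[C@]3(COS(C)(=O)=O)CCC(C)=C[C@H]3c3ccc4[nH]cc(C(C)(C)C=C)c4c3)cc12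
F4 | step 6 | (3E)-2-methylidene-4-[3-(2-methylbut-3-en-2-yl)-1-tosylindol-5-yl]but-3-en-1-ol | C=C(CO)/C=C/c1ccc2c(c1)c(C(C)(C)C=C)cn2S(=O)(=O)c1ccc(C)cc1
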